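**Retrosynthetic overview**
1. The 4α‑CHO is made last, from the 4α‑methyl group, by 1,5‑hydrogen transfer to a 6α‑alkoxy radical (nitrite photolysis → 18‑oxime → aldehyde).
2. The butenolide is cut at C5'–C4' (key bond): a polarity‑reversed β‑acylvinyl chromium reagent from a (Z)‑β‑iodocrotonate adds to a C5' aldehyde under ligand control and lactonises in the same operation.
3. The C5' aldehyde comes from a tertiary vinyl carbinol by one‑carbon homologation with 1,3‑transposition ([2,3]‑shift of a nucleophilic alkoxy(amino)carbene), then amide → aldehyde.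
4. The 8α‑carbinol comes from an exocyclic alkene (α‑epoxidation, hydride opening) of (+)‑larixol, which supplies C5, C6, C9 and C10.
5. Ring order: rings A and B are present from the start; the butenolide ring is closed in the coupling step.

**Assumptions**
- (+)‑Larixol, the main diterpene alcohol of larch oleoresin, is taken as the commercial chiral‑pool starting material.
- The target is made as the open 6α‑hydroxy aldehyde drawn; in solution it may be in ring–chain equilibrium with its 6α,18‑lactol.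
- The ligand antipode named in step 6 is taken to direct Si‑face addition; if the sense proves opposite, its mirror image is used with nothing else changed.
- Labdane numbering is used for the C20 part (C18 = 4α‑methyl, C19 = 4β‑methyl, C20 = 10β‑methyl; 5α‑H, 9α‑H throughout); butenolide atoms are C2'–C5'.

**Step 1**
Reactants: 1 (+)‑larixol [(13S)‑labda‑8(17),14‑diene‑6α,13‑diol]
Product: 2 (13S)‑8α,17‑epoxylabd‑14‑ene‑6α,13‑diol
Conditions: mCPBA (1.1 equiv), NaHCO3, CH2Cl2, 0 °C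
Reagents that add atoms: mCPBA, O=C(OO)c1cccc(Cl)c1
Why: Prilezhaev epoxidation, in which the 1,1‑disubstituted C8=C17 alkene reacts much faster than the monosubstituted vinyl group and the peracid comes from the α‑face (the β‑face is screened by the axial C10 methyl, the α‑face carries the hydrogen‑bonding 6α‑OH), which sets the 8α‑oxygen.

**Step 2**
Reactants: 2 (13S)‑8α,17‑epoxylabd‑14‑ene‑6α,13‑diol
Product: 3 (13S)‑labd‑14‑ene‑6α,8α,13‑triol
Conditions: LiAlH4 (3 equiv), THF, 0 → 60 °C; aq. NaOH work‑up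
Reagents that add atoms: none
Why: Hydride opening of the epoxide by SN2 attack at the unhindered C17 methylene gives the 8β‑methyl/8α‑hydroxy carbinol with the C8 configuration fixed in step 1 untouched.

**Step 3**
Reactants: 3 (13S)‑labd‑14‑ene‑6α,8α,13‑triol; 4 N,N‑dimethylformamide dimethyl acetal
Product: 7 N,N‑dimethyl‑(13E)‑6α,8α‑dihydroxylabd‑13‑ene‑15‑carboxamide, via 13‑O‑amide acetal 5 (not isolated), via alkoxy(dimethylamino)carbene 6 (not isolated)
Conditions: 4 (6 equiv), xylenes, 140 °C, sealed, 16 h; K2CO3, MeOH/H2O, rt; chromatography on AgNO3‑impregnated SiO2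
Reagents that add atoms: none
Why: Büchi [2,3]‑sigmatropic rearrangement, in which the nucleophilic carbene carbon (a carbamoyl‑anion equivalent) bonds to the terminal C15 as the C13–O bond breaks, so only the allylic 13‑hydroxyl is homologated (the 6‑ and 8‑hydroxyls are regenerated on work‑up) and the 13S centre is traded for the C13=C14 alkene, with the larger C12 chain pseudo‑equatorial giving 13E as the major isomer (about 2:1 expected), separated from 13Z on silver nitrate silica.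

**Step 4**
Reactants: 7 N,N‑dimethyl‑(13E)‑6α,8α‑dihydroxylabd‑13‑ene‑15‑carboxamide
Product: 8 (13E)‑6α,8α‑dihydroxylabd‑13‑ene‑15‑carbaldehyde
Conditions: Cp2Zr(H)Cl (4.5 equiv), THF, rt, 30 min; H2O/SiO2; used at once
Reagents that add atoms: none
Why: Georg‑type amide reduction, in which Cp2Zr(H)Cl adds once to the tertiary amide to give a zirconated hemiaminal that releases the aldehyde only on work‑up, so there is no over‑reduction and no base to move the β,γ‑alkene into conjugation, while the free hydroxyls merely consume extra reagent.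

**Step 5**
Reactants: 9 ethyl but‑2‑ynoate
Product: 10 ethyl (Z)‑3‑iodobut‑2‑enoate
Conditions: NaI (1.6 equiv), AcOH, 110 °C
Reagents that add atoms: sodium iodide, [Na+].[I-]
Why: Conjugate hydroiodination of the ynoate is an anti addition of H–I and gives the (Z)‑β‑iodo enoate, the geometry needed for lactonisation in step 6.

**Step 6**
Reactants: 8 (13E)‑6α,8α‑dihydroxylabd‑13‑ene‑15‑carbaldehyde; 10 ethyl (Z)‑3‑iodobut‑2‑enoate
Product: 12 (5R)‑5‑[(13E)‑6α,8α‑dihydroxylabd‑13‑en‑15‑yl]‑4‑methylfuran‑2(5H)‑one, via (Z)‑γ‑hydroxy enoate 11 (not isolated)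
Conditions: CrCl2 (4 equiv), ligand L* = N‑{2‑[(4S)‑4‑tert‑butyl‑4,5‑dihydro‑1,3‑oxazol‑2‑yl]‑6‑methylphenyl}methanesulfonamide (4.4 equiv), Et3N (4.4 equiv), NiCl2 (2 mol %), 10 (2 equiv), THF, rt; aq. NaHCO3/serine work‑up; PPTS (cat.), CH2Cl2, rt
Reagents that add atoms: none
Why: Asymmetric Nozaki–Hiyama–Kishi coupling, in which the enoate β‑carbon, normally an acceptor, becomes a donor (a β‑acylvinyl anion, i.e. a homoenolate equivalent at the acrylate oxidation level) through Ni insertion into C–I and transfer to chromium, and this vinylchromium, which tolerates the free diol, adds to the aldehyde carbon (also an acceptor) from the Si face inside the chiral sulfonamide complex to set 5'R with no help from the remote decalin centres, after which the (Z)‑γ‑oxido ester closes to the butenolide.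

**Step 7**
Reactants: 12 (5R)‑5‑[(13E)‑6α,8α‑dihydroxylabd‑13‑en‑15‑yl]‑4‑methylfuran‑2(5H)‑one
Product: 15 (5R)‑5‑[(13E)‑6α,8α‑dihydroxy‑18‑(hydroxyimino)labd‑13‑en‑15‑yl]‑4‑methylfuran‑2(5H)‑one, via 6‑nitrite ester 13 (not isolated), via 18‑nitroso compound 14 (not isolated)
Conditions: t‑BuONO (3 equiv), CH2Cl2, 0 °C → rt, dark; evaporate; hν (365 nm), PhH, 15 °C, Ar; i‑PrOH, 50 °C
Reagents that add atoms: tert‑butyl nitrite, CC(C)(C)ON=O
Why: Barton nitrite photolysis, in which nitrite exchange takes the secondary 6α‑OH in preference to the hindered tertiary 8α‑OH, homolysis gives the 6α‑alkoxy radical, and 1,5‑hydrogen transfer occurs from the 4α‑methyl group that lies parallel to the 6α‑oxygen at about 2.5 Å (the 4β‑methyl is about 3.5 Å away), so NO recombination and tautomerisation place the oxime on C18 and set the C4 stereocentre by proximity.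

**Step 8**
Reactants: 15 (5R)‑5‑[(13E)‑6α,8α‑dihydroxy‑18‑(hydroxyimino)labd‑13‑en‑15‑yl]‑4‑methylfuran‑2(5H)‑one
Product: 17 (5R)‑5‑[(13E)‑6α,8α‑dihydroxy‑18‑oxolabd‑13‑en‑15‑yl]‑4‑methylfuran‑2(5H)‑one (target), via 18‑imine 16 (not isolated)
Conditions: TiCl3 (aq. HCl solution, 3 equiv), NH4OAc, THF/H2O, rt
Reagents that add atoms: water, O
Why: Timms–Wildsmith reductive deoximation, in which trivalent titanium cleaves the N–O bond and the imine is hydrolysed at about pH 5, conditions that leave the butenolide with its base‑labile C5' centre, the trisubstituted alkene and the tertiary alcohol intact.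

**Compound list**
1 | (+)‑larixol, (13S)‑labda‑8(17),14‑diene‑6α,13‑diol | C=C[C@@](C)(O)CC[C@@H]1[C@@]2(C)CCCC(C)(C)[C@@H]2[C@@H](O)CC1=C | starting material
2 | (13S)‑8α,17‑epoxylabd‑14‑ene‑6α,13‑diol | C=C[C@@](C)(O)CC[C@@H]1[C@@]2(C)CCCC(C)(C)[C@@H]2[C@@H](O)C[C@]13CO3 | intermediate
3 | (13S)‑labd‑14‑ene‑6α,8α,13‑triol | C=C[C@@](C)(O)CC[C@@H]1[C@@]2(C)CCCC(C)(C)[C@@H]2[C@@H](O)C[C@@]1(C)O | intermediate
4 | N,N‑dimethylformamide dimethyl acetal | COC(OC)N(C)C | starting material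
5 | 13‑O‑[(dimethylamino)(methoxy)methyl] ether of 3 (mixed amide acetal, not isolated) | C=C[C@@](C)(OC(OC)N(C)C)CC[C@@H]1[C@@]2(C)CCCC(C)(C)[C@@H]2[C@@H](O)C[C@@]1(C)O | intermediate
6 | 13‑O‑[(dimethylamino)methylidene] carbene of 3 (alkoxy(dimethylamino)carbene, not isolated) | C=C[C@@](C)(O[C]N(C)C)CC[C@@H]1[C@@]2(C)CCCC(C)(C)[C@@H]2[C@@H](O)C[C@@]1(C)O | intermediate
7 | N,N‑dimethyl‑(13E)‑6α,8α‑dihydroxylabd‑13‑ene‑15‑carboxamide | CN(C)C(=O)C/C=C(\C)CC[C@@H]1[C@@]2(C)CCCC(C)(C)[C@@H]2[C@@H](O)C[C@@]1(C)O | intermediate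
8 | (13E)‑6α,8α‑dihydroxylabd‑13‑ene‑15‑carbaldehyde | O=CC/C=C(\C)CC[C@@H]1[C@@]2(C)CCCC(C)(C)[C@@H]2[C@@H](O)C[C@@]1(C)O | intermediate
9 | ethyl but‑2‑ynoate | CC#CC(=O)OCC | starting material
10 | ethyl (Z)‑3‑iodobut‑2‑enoate | C/C(I)=C/C(=O)OCC | intermediate
11 | ethyl (2Z,4R)‑4‑hydroxy‑3‑methyl‑5‑[(13E)‑6α,8α‑dihydroxylabd‑13‑en‑15‑yl]pent‑2‑enoate (present as its chromium alkoxide, not isolated) | CCOC(=O)/C=C(/C)[C@H](O)C/C=C(\C)CC[C@@H]1[C@@]2(C)CCCC(C)(C)[C@@H]2[C@@H](O)C[C@@]1(C)O | intermediate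
12 | (5R)‑5‑[(13E)‑6α,8α‑dihydroxylabd‑13‑en‑15‑yl]‑4‑methylfuran‑2(5H)‑one | CC1=CC(=O)O[C@@H]1C/C=C(\C)CC[C@@H]1[C@@]2(C)CCCC(C)(C)[C@@H]2[C@@H](O)C[C@@]1(C)O | intermediate
13 | 6α‑nitrite ester of 12 (not isolated) | CC1=CC(=O)O[C@@H]1C/C=C(\C)CC[C@@H]1[C@@]2(C)CCCC(C)(C)[C@@H]2[C@@H](ON=O)C[C@@]1(C)O | intermediate
14 | 18‑nitroso derivative of 12 (4α‑CH2N=O, not isolated) | CC1=CC(=O)O[C@@H]1C/C=C(\C)CC[C@@H]1[C@@]2(C)CCC[C@@](C)(CN=O)[C@@H]2[C@@H](O)C[C@@]1(C)O | intermediate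
15 | (5R)‑5‑[(13E)‑6α,8α‑dihydroxy‑18‑(hydroxyimino)labd‑13‑en‑15‑yl]‑4‑methylfuran‑2(5H)‑one | CC1=CC(=O)O[C@@H]1C/C=C(\C)CC[C@@H]1[C@@]2(C)CCC[C@@](C)(/C=N/O)[C@@H]2[C@@H](O)C[C@@]1(C)O | intermediate
16 | 18‑imine of the target (not isolated) | CC1=CC(=O)O[C@@H]1C/C=C(\C)CC[C@@H]1[C@@]2(C)CCC[C@@](C)(C=N)[C@@H]2[C@@H](O)C[C@@]1(C)O | intermediate
17 | (5R)‑5‑[(13E)‑6α,8α‑dihydroxy‑18‑oxolabd‑13‑en‑15‑yl]‑4‑methylfuran‑2(5H)‑one | CC1=CC(=O)O[C@@H]1C/C=C(\C)CC[C@@H]1[C@@]2(C)CCC[C@@](C)(C=O)[C@@H]2[C@@H](O)C[C@@]1(C)O | target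

**Totals**
Total steps: 8. Longest linear sequence: 7 (steps 1, 2, 3, 4, 6, 7, 8); step 5 is a one‑step side branch.

**Three steps most likely to fail, with fallbacks**

Step 6. Facial selectivity rests on the ligand alone, and the β,γ‑unsaturated aldehyde can slip into conjugation. The fallback sets out from aldehyde 8 and comes back at butenolide 12. Me2Zn/ProPhenol‑catalysed addition of methyl propiolate (ligand antipode chosen for the (R)‑carbinol) gives the γ‑hydroxy ynoate F6. Me2CuLi (THF, −78 °C) then adds methyl syn across the triple bond, and the resulting (Z)‑γ‑hydroxy enoate lactonises on mildly acidic work‑up to 12.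

Step 3. The 13E/13Z ratio is modest and the thermal step runs on a free triol. The fallback sets out from triol 3 and comes back at aldehyde 8, fixing the alkene geometry by syn carbometalation.
- OsO4 (cat.)/NaIO4 in aq. THF degrades the vinyl carbinol to the 14,15‑dinor methyl ketone F1.
- N‑(trimethylsilyl)imidazole gives its 6,8‑bis(trimethylsilyl) ether F2.
- LiN(iPr)2, ClP(O)(OEt)2, then LiN(iPr)2 (2.2 equiv) converts the methyl ketone, by way of its kinetic enol phosphate, into the terminal alkyne F3.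
- Me3Al with Cp2ZrCl2 (cat.) adds methyl and aluminium syn across the alkyne; the alkenylalanate formed with n‑BuLi opens oxirane to give the silylated (13E)‑homoallylic alcohol F4.
- K2CO3/MeOH removes both silyl groups to give the (13E)‑homoallylic triol F5.
- TEMPO/PhI(OAc)2 oxidises only the primary hydroxyl of F5 to aldehyde 8.

Step 7. The nitrite photolysis is run late, on a substrate carrying a tertiary alcohol, a trisubstituted alkene and the butenolide. The fallback sets out from triol 3 and comes back at target 17, moving the C–H oxidation ahead of the side‑chain work and carrying the aldehyde as a cyclic acetal.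
- t‑BuONO, then hν (365 nm), gives the 18‑oxime triol F7.
- TiCl3/NH4OAc, then MeOH/PPTS, gives the 6α,18‑cyclic methyl acetal F8.
- Acetal 4 at 140 °C gives the homologated amide acetal F9.
- Cp2Zr(H)Cl gives the aldehyde acetal F10.
- The Ni/Cr coupling with 10 under the step 6 conditions gives the butenolide acetal F11.
- Aq. AcOH/THF at rt releases target 17.

**Further compounds**
F1 | step 3 | 6α,8α‑dihydroxy‑14,15‑dinorlabdan‑13‑one | CC(=O)CC[C@@H]1[C@@]2(C)CCCC(C)(C)[C@@H]2[C@@H](O)C[C@@]1(C)O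
F2 | step 3 | 6α,8α‑bis(trimethylsilyloxy)‑14,15‑dinorlabdan‑13‑one | CC(=O)CC[C@@H]1[C@@]2(C)CCCC(C)(C)[C@@H]2[C@@H](O[Si](C)(C)C)C[C@@]1(C)O[Si](C)(C)C
F3 | step 3 | terminal alkyne, 9‑(but‑3‑ynyl) decalin with 6α,8α‑bis(trimethylsilyloxy) groups | C#CCC[C@@H]1[C@@]2(C)CCCC(C)(C)[C@@H]2[C@@H](O[Si](C)(C)C)C[C@@]1(C)O[Si](C)(C)C
F4 | step 3 | 2‑[(13E)‑6α,8α‑bis(trimethylsilyloxy)labd‑13‑en‑15‑yl]... written as (13E)‑15‑(hydroxymethyl)labd‑13‑ene 6α,8α‑bis(trimethylsilyl) ether | OCC/C=C(\C)CC[C@@H]1[C@@]2(C)CCCC(C)(C)[C@@H]2[C@@H](O[Si](C)(C)C)C[C@@]1(C)O[Si](C)(C)C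
F5 | step 3 | (13E)‑15‑(hydroxymethyl)labd‑13‑ene‑6α,8α‑diol | OCC/C=C(\C)CC[C@@H]1[C@@]2(C)CCCC(C)(C)[C@@H]2[C@@H](O)C[C@@]1(C)O
F6 | step 6 | methyl (4R)‑4‑hydroxy‑5‑[(13E)‑6α,8α‑dihydroxylabd‑13‑en‑15‑yl]pent‑2‑ynoate | COC(=O)C#C[C@H](O)C/C=C(\C)CC[C@@H]1[C@@]2(C)CCCC(C)(C)[C@@H]2[C@@H](O)C[C@@]1(C)O
F7 | step 7 | (13S)‑18‑(hydroxyimino)labd‑14‑ene‑6α,8α,13‑triol | C=C[C@@](C)(O)CC[C@@H]1[C@@]2(C)CCC[C@@](C)(/C=N/O)[C@@H]2[C@@H](O)C[C@@]1(C)O
F8 | step 7 | (13S)‑6α,18‑epoxy‑18‑methoxylabd‑14‑ene‑8α,13‑diol | C=C[C@@](C)(O)CC[C@@H]1[C@@]2(C)CCC[C@@](C)(C(OC)O3)[C@@H]2[C@@H]3C[C@@]1(C)O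
F9 | step 7 | N,N‑dimethyl‑(13E)‑6α,18‑epoxy‑8α‑hydroxy‑18‑methoxylabd‑13‑ene‑15‑carboxamide | CN(C)C(=O)C/C=C(\C)CC[C@@H]1[C@@]2(C)CCC[C@@](C)(C(OC)O3)[C@@H]2[C@@H]3C[C@@]1(C)O
F10 | step 7 | (13E)‑6α,18‑epoxy‑8α‑hydroxy‑18‑methoxylabd‑13‑ene‑15‑carbaldehyde | O=CC/C=C(\C)CC[C@@H]1[C@@]2(C)CCC[C@@](C)(C(OC)O3)[C@@H]2[C@@H]3C[C@@]1(C)O
F11 | step 7 | (5R)‑5‑[(13E)‑6α,18‑epoxy‑8α‑hydroxy‑18‑methoxylabd‑13‑en‑15‑yl]‑4‑methylfuran‑2(5H)‑one | CC1=CC(=O)O[C@@H]1C/C=C(\C)CC[C@@H]1[C@@]2(C)CCC[C@@](C)(C(OC)O3)[C@@H]2[C@@H]3C[C@@]1(C)O
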